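The cyclobutane C4–C5–C11–C10 carries a substituent on every carbon and C10 is quaternary; cutting C4–C5 and C10–C11 gives a trisubstituted alkene (C4=C10) and a two-carbon ketene equivalent (C5, C11). Step 5 joins the two in one operation: a chiral keteniminium ion, made from a 3-benzyloxypropanamide of trans-2,5-dimethylpyrrolidine, adds to the (E)-bis-silyl ether of 2-methylbut-2-ene-1,4-diol, forming both bonds, the ring and the C4, C10 and C11 stereocentres, and leaving a C5 ketone. That ketone takes C6–C8; the C9 arm then closes the seven-membered ring, and the differentiated C3 and C1 arms close ring A.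

Key step: step 5

Numbering: C1 ring A carbonyl, C2 =CH, C3 =C(CH3), C4 and C11 the cyclobutane CH groups next to C3 and C1, C5 the cyclobutane CH bearing C6(CH3)2, C7 (senecioate), C8 (CH2), C9 (isovalerate), C10 (quaternary, CH3). Upper face = cyclobutane face of the C10 methyl; lower face = face of C9. TBS = tert-butyldimethylsilyl, TBDPS = tert-butyldiphenylsilyl, Bn = benzyl.

Assumption: the sense of induction of the ferrocenyl diphosphine in step 11 is taken to be as drawn; should it prove opposite, the mirror-image ligand is used and nothing else changes. The enantiomer of the auxiliary that gives 12 is used in steps 1 and 5.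

Step 1
Reactants: 1 3-(benzyloxy)propanoic acid; 2 trans-2,5-dimethylpyrrolidine
Product: 4 3-(benzyloxy)-1-(trans-2,5-dimethylpyrrolidin-1-yl)propan-1-one, via acid chloride 3 (not isolated)
Conditions: (COCl)2, DMF (cat.), CH2Cl2, 0 °C → rt; then 2, Et3N, CH2Cl2, 0 °C → rt
Reagents that add atoms: oxalyl chloride, ClC(=O)C(=O)Cl (supplies the chlorine of 3; no atom of it remains in 4)
Why: Acid chloride formation and N-acylation cope with the hindered secondary amine, and no stereocentre is touched.

Step 2
Reactants: 5 (tert-butyldiphenylsilyloxy)acetaldehyde; 6 ethyl 2-(triphenylphosphoranylidene)propanoate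
Product: 7 ethyl (E)-4-(tert-butyldiphenylsilyloxy)-2-methylbut-2-enoate
Conditions: CH2Cl2, rt → 40 °C
Reagents that add atoms: none
Why: Wittig olefination with a stabilised α-branched ylide should give the (E)-enoate, which places the future C3 arm cis to the future C10 methyl.

Step 3
Reactants: 7 ethyl (E)-4-(tert-butyldiphenylsilyloxy)-2-methylbut-2-enoate
Product: 8 (E)-4-(tert-butyldiphenylsilyloxy)-2-methylbut-2-en-1-ol
Conditions: iBu2AlH (2.2 equiv), CH2Cl2, −78 °C; aq potassium sodium tartrate
Reagents that add atoms: none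
Why: Aluminium hydride 1,2-reduction of the enoate gives the allylic alcohol without touching the silyl ether or the alkene geometry.

Step 4
Reactants: 8 (E)-4-(tert-butyldiphenylsilyloxy)-2-methylbut-2-en-1-ol
Product: 9 (E)-1-(tert-butyldimethylsilyloxy)-4-(tert-butyldiphenylsilyloxy)-2-methylbut-2-ene
Conditions: TBSCl, imidazole, DMF, rt
Reagents that add atoms: tert-butyldimethylsilyl chloride, CC(C)(C)[Si](C)(C)Cl
Why: Silylation of the primary alcohol puts the more labile silyl group on the future neopentyl C9 oxygen, which has to be freed first, and the robust TBDPS group on the C3 oxygen.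

Step 5
Reactants: 4 3-(benzyloxy)-1-(trans-2,5-dimethylpyrrolidin-1-yl)propan-1-one (the enantiomer that delivers 12); 9 (E)-1-(tert-butyldimethylsilyloxy)-4-(tert-butyldiphenylsilyloxy)-2-methylbut-2-ene
Product: 12 cyclobutanone (C5 ketone; C10 bears CH3 and CH2OTBS; C4 bears CH2OTBDPS; C11 bears CH2OBn; both arms cis to the C10 methyl), via keteniminium triflate 10 (not isolated), via cyclobutaniminium triflate 11 (not isolated)
Conditions: Tf2O (1.1 equiv), 2,4,6-collidine (1.2 equiv), 9 (2 equiv), ClCH2CH2Cl, −20 °C → 60 °C; then aq NaHCO3, 40 °C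
Reagents that add atoms: water, O (the C5 carbonyl oxygen); trifluoromethanesulfonic anhydride, O=S(=O)(OS(=O)(=O)C(F)(F)F)C(F)(F)F (triflate counter-ion of 10 and 11 only)
Why: O-Triflation of amide 4 and loss of the α-proton to collidine give keteniminium ion 10, whose central carbon C5 is attacked by the less substituted alkene carbon C4; the tertiary cation developing at C10 is then captured by the enamine carbon C11, and hydrolysis of iminium salt 11 frees the ketone. The closest known reaction type is the keteniminium–alkene [2+2] cycloaddition of triflic-anhydride-activated tertiary amides that carry C2-symmetric pyrrolidines. The four-membered ring closes in a stepwise polar [2+2] mode, the C10–C11 bond forming last by cation–enamine collapse. C10 is fixed by the auxiliary, whose 2,5-methyl groups shield one face of the ion and so select the alkene face; C4 follows from the (E) geometry, which suprafacial addition transfers as the cis relation of the C3 arm and the C10 methyl; C11 lies next to the iminium and later the ketone carbon and should settle during the basic hydrolysis with its arm trans to the bulkier CH2OTBS group, that is cis to the C4 arm. The step needs regiocontrol, retention of alkene geometry and face selection, which come from the polarisation of the trisubstituted alkene, from fast ring closure and from the auxiliary, while silyl and benzyl ethers are inert to the ion.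

Step 6
Reactants: 12 cyclobutanone
Product: 13 tertiary cyclobutanol (C5 bears OH on the upper face and the 2-methylbut-3-en-2-yl group on the lower face, cis to C9)
Conditions: Me2C=CHCH2MgCl (1.5 equiv), THF, −78 °C; aq NH4Cl
Reagents that add atoms: 3-methylbut-2-en-1-ylmagnesium chloride, CC(C)=CC[Mg]Cl
Why: Allylic Grignard addition through a six-membered SE2′ transition state (reverse prenylation) delivers the dimethyl-substituted terminus to the strained ketone from the lower face, anti to both α-arms and the C10 methyl, so that C6 ends cis to C9.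

Step 7
Reactants: 13 tertiary cyclobutanol
Product: 14 aldehyde (C5 bears OH and C(CH3)2CHO; C7 is the aldehyde carbon)
Conditions: O3, CH2Cl2/MeOH, −78 °C; then Me2S, −78 °C → rt
Reagents that add atoms: ozone, [O-][O+]=O
Why: Ozonolysis with reductive work-up cleaves the only C=C bond to an aldehyde that has no α-hydrogen and cannot epimerise or eliminate.

Step 8
Reactants: 14 aldehyde
Product: 15 β-ketophosphonate (C5 bears OH and C(CH3)2C(=O)CH2P(O)(OMe)2; C7 ketone, C8 methylene)
Conditions: (MeO)2P(O)CHN2 (1.5 equiv), SnCl2 (20 mol %), CH2Cl2, rt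
Reagents that add atoms: dimethyl (diazomethyl)phosphonate, COP(=O)(OC)C=[N+]=[N-]
Why: Roskamp homologation (addition of the diazo carbon to the tin-activated aldehyde, 1,2-hydride shift, loss of N2) gives the ketophosphonate under neutral conditions that spare the tertiary β-hydroxyl.

Step 9
Reactants: 15 β-ketophosphonate
Product: 16 primary alcohol (as 15 with free C9 hydroxyl)
Conditions: HF·pyridine, pyridine, THF, 0 °C → rt
Reagents that add atoms: none
Why: Fluoride desilylation cleaves the primary TBS ether much faster than the bulkier TBDPS ether and leaves the benzyl ether alone.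

Step 10
Reactants: 16 primary alcohol
Product: 18 bicyclic enone (seven-membered ring closed; C7 ketone; C8=C9; C5 hydroxyl on the upper face), via aldehyde 17 (not isolated)
Conditions: Dess–Martin periodinane, pyridine, CH2Cl2, 0 °C → rt; then LiCl, iPr2NEt, MeCN, rt → 40 °C
Reagents that add atoms: none
Why: Dess–Martin oxidation gives the non-enolisable C9 aldehyde, and an intramolecular Horner–Wadsworth–Emmons reaction under Masamune–Roush conditions (no alkoxide, hence no retro-aldol at C5–C6) forms C8=C9 and closes the seven-membered ring as the cis-enone, possible because C6 and C9 share the lower face.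

Step 11
Reactants: 18 bicyclic enone
Product: 20 β-hydroxy ketone (C9 hydroxyl on the side of C11; C7 ketone), via pinacolboronate 19 (not isolated)
Conditions: CuCl (5 mol %), NaOtBu (10 mol %), (R)-1-[(SP)-2-(diphenylphosphino)ferrocenyl]ethyldicyclohexylphosphine (6 mol %), B2pin2 (1.2 equiv), MeOH (2 equiv), THF, rt; then NaBO3·4H2O, THF/H2O, rt
Reagents that add atoms: sodium perborate, [Na+].[O-]OB=O (the C9 oxygen); bis(pinacolato)diboron, CC1(C)OB(OC1(C)C)B1OC(C)(C)C(C)(C)O1 (boron group of 19 only)
Why: Copper-catalysed asymmetric conjugate borylation puts boron on C9 on the enone face chosen by the chiral diphosphine (the substrate itself is almost unbiased there), and perborate oxidation replaces boron by hydroxyl with retention, which sets C9.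

Step 12
Reactants: 20 β-hydroxy ketone
Product: 21 diol monoester (C9 isovalerate; free C7 hydroxyl anti to O9, on the side of C4)
Conditions: 3-methylbutanal (5 equiv), SmI2 (30 mol %, premixed with the aldehyde), THF, −10 °C
Reagents that add atoms: 3-methylbutanal, CC(C)CC=O
Why: Evans–Tishchenko reduction: the samarium-bound hemiacetal formed on O9 passes its hydride intramolecularly to C7, giving the 1,3-anti diol with the isovalerate already on O9, while the C5 hydroxyl points away from C7 and cannot compete.

Step 13
Reactants: 21 diol monoester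
Product: 22 diester (C7 3-methylbut-2-enoate, C9 isovalerate, free C5 hydroxyl)
Conditions: Me2C=CHCOCl (1.5 equiv), pyridine, DMAP (cat.), CH2Cl2, 0 °C → rt
Reagents that add atoms: 3-methylbut-2-enoyl chloride, CC(C)=CC(=O)Cl
Why: Nucleophile-catalysed acylation reaches the secondary C7 alcohol but not the far more hindered tertiary C5 alcohol, and pyridine as the only base limits deconjugation of the senecioyl group.

Step 14
Reactants: 22 diester
Product: 23 tert-alkyl methyl oxalate (C5–O–CO–CO2Me)
Conditions: MeO2CCOCl (3 equiv), Et3N, DMAP, CH2Cl2, 0 °C → rt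
Reagents that add atoms: methyl chlorooxoacetate, COC(=O)C(=O)Cl
Why: Acylation with the small, very reactive oxalyl half-ester chloride converts the only free hydroxyl into the radical precursor for deoxygenation.

Step 15
Reactants: 23 tert-alkyl methyl oxalate
Product: 24 deoxygenated diester (C5–H on the upper face)
Conditions: Bu3SnH (2 equiv), AIBN (cat.), toluene, 110 °C
Reagents that add atoms: none
Why: Radical deoxygenation of the tert-alkyl methyl oxalate (Dowd–Barton variant of the Barton–McCombie reaction) passes through a bridgehead cyclobutyl radical that can take hydrogen only on the upper face, because C6 is tied to C10 underneath, which sets C5.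

Step 16
Reactants: 24 deoxygenated diester
Product: 25 primary alcohol (free C3 hydroxyl)
Conditions: HF·pyridine (excess), THF, rt
Reagents that add atoms: none
Why: Fluoride desilylation removes the primary TBDPS ether under mildly acidic conditions that spare both esters and the benzyl ether.

Step 17
Reactants: 25 primary alcohol
Product: 26 aldehyde (C4–CHO)
Conditions: Dess–Martin periodinane, pyridine, CH2Cl2, 0 °C → rt
Reagents that add atoms: none
Why: Buffered Dess–Martin oxidation gives the aldehyde, whose α-carbon C4 keeps its arm on the upper face, the only open one once the lower face is bridged.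

Step 18
Reactants: 26 aldehyde
Product: 27 secondary alcohol (C4–CH(OH)CH3, both C3 epimers)
Conditions: MeMgBr (1.2 equiv), THF, −78 °C; aq NH4Cl
Reagents that add atoms: methylmagnesium bromide, C[Mg]Br
Why: Grignard addition is much faster to the aldehyde than to the two hindered esters at −78 °C, and the unselective carbinol centre is removed by oxidation in step 20.

Step 19
Reactants: 27 secondary alcohol
Product: 28 diol (C11–CH2OH and C4–CH(OH)CH3)
Conditions: BCl3 (3 equiv), C6HMe5 (4 equiv), CH2Cl2, −78 °C; then MeOH
Reagents that add atoms: none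
Why: Lewis-acid debenzylation with pentamethylbenzene as a non-basic cation scavenger removes the benzyl group at low temperature and spares the esters and the senecioate double bond, which hydrogenolysis would endanger.

Step 20
Reactants: 28 diol
Product: 29 keto aldehyde (C4–COCH3 and C11–CHO)
Conditions: Dess–Martin periodinane (3 equiv), pyridine, CH2Cl2, 0 °C → rt
Reagents that add atoms: none
Why: One Dess–Martin oxidation turns the secondary alcohol into the C3 methyl ketone and the primary alcohol into the C1 aldehyde.

Step 21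
Reactants: 29 keto aldehyde
Product: 30 β-ketophosphonate (C11–C(=O)CH2P(O)(OMe)2 and C4–COCH3)
Conditions: (MeO)2P(O)CHN2 (1.5 equiv), SnCl2 (20 mol %), CH2Cl2, rt
Reagents that add atoms: dimethyl (diazomethyl)phosphonate, COP(=O)(OC)C=[N+]=[N-]
Why: Roskamp homologation is selective for the aldehyde over the methyl ketone and installs C2 as the phosphonate-bearing methylene next to the new C1 ketone.

Step 22
Reactants: 30 β-ketophosphonate
Product: 31 CNP0214473.1 (target)
Conditions: NaH (1.1 equiv), THF, 0 °C → 40 °C
Reagents that add atoms: none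
Why: Intramolecular Horner–Wadsworth–Emmons reaction of the C2 phosphonate carbanion with the C3 ketone closes the six-membered ring A as the enone; the two upper-face arms are held close by the bicyclic core and no stereocentre is formed.

Compound list
1 | 3-(benzyloxy)propanoic acid | OC(=O)CCOCc1ccccc1 | starting material
2 | trans-2,5-dimethylpyrrolidine (single enantiomer; configuration of the auxiliary not encoded in the SMILES of 2, 4, 10 and 11) | CC1CCC(C)N1 | starting material
3 | 3-(benzyloxy)propanoyl chloride (not isolated) | ClC(=O)CCOCc1ccccc1 | intermediate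
4 | 3-(benzyloxy)-1-(trans-2,5-dimethylpyrrolidin-1-yl)propan-1-one | CC1CCC(C)N1C(=O)CCOCc1ccccc1 | intermediate
5 | (tert-butyldiphenylsilyloxy)acetaldehyde | CC(C)(C)[Si](OCC=O)(c1ccccc1)c1ccccc1 | starting material
6 | ethyl 2-(triphenylphosphoranylidene)propanoate | CCOC(=O)C(C)=P(c1ccccc1)(c1ccccc1)c1ccccc1 | starting material
7 | ethyl (E)-4-(tert-butyldiphenylsilyloxy)-2-methylbut-2-enoate | CCOC(=O)/C(C)=C/CO[Si](c1ccccc1)(c1ccccc1)C(C)(C)C | intermediate
8 | (E)-4-(tert-butyldiphenylsilyloxy)-2-methylbut-2-en-1-ol | OC/C(C)=C/CO[Si](c1ccccc1)(c1ccccc1)C(C)(C)C | intermediate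
9 | (E)-1-(tert-butyldimethylsilyloxy)-4-(tert-butyldiphenylsilyloxy)-2-methylbut-2-ene | CC(C)(C)[Si](C)(C)OC/C(C)=C/CO[Si](c1ccccc1)(c1ccccc1)C(C)(C)C | intermediate
10 | keteniminium triflate from 4 (not isolated) | CC1CCC(C)[N+]1=C=CCOCc1ccccc1.[O-]S(=O)(=O)C(F)(F)F | intermediate
11 | cyclobutaniminium triflate, substituents as in 12 (not isolated) | CC(C)(C)[Si](C)(C)OC[C@@]1(C)[C@H](COCc2ccccc2)C(=[N+]2C(C)CCC2C)[C@@H]1CO[Si](c1ccccc1)(c1ccccc1)C(C)(C)C.[O-]S(=O)(=O)C(F)(F)F | intermediate
12 | 2-(benzyloxymethyl)-4-(tert-butyldiphenylsilyloxymethyl)-3-(tert-butyldimethylsilyloxymethyl)-3-methylcyclobutan-1-one, both arms cis to the 3-methyl | CC(C)(C)[Si](C)(C)OC[C@@]1(C)[C@H](COCc2ccccc2)C(=O)[C@@H]1CO[Si](c1ccccc1)(c1ccccc1)C(C)(C)C | intermediate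
13 | tertiary cyclobutanol, C5 with OH (upper face) and 2-methylbut-3-en-2-yl (lower face) | CC(C)(C)[Si](C)(C)OC[C@@]1(C)[C@H](COCc2ccccc2)[C@@](O)(C(C)(C)C=C)[C@@H]1CO[Si](c1ccccc1)(c1ccccc1)C(C)(C)C | intermediate
14 | C7 aldehyde | CC(C)(C)[Si](C)(C)OC[C@@]1(C)[C@H](COCc2ccccc2)[C@@](O)(C(C)(C)C=O)[C@@H]1CO[Si](c1ccccc1)(c1ccccc1)C(C)(C)C | intermediate
15 | C7 ketone, C8 dimethyl phosphonate | CC(C)(C)[Si](C)(C)OC[C@@]1(C)[C@H](COCc2ccccc2)[C@@](O)(C(C)(C)C(=O)CP(=O)(OC)OC)[C@@H]1CO[Si](c1ccccc1)(c1ccccc1)C(C)(C)C | intermediate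
16 | C9 primary alcohol | OC[C@@]1(C)[C@H](COCc2ccccc2)[C@@](O)(C(C)(C)C(=O)CP(=O)(OC)OC)[C@@H]1CO[Si](c1ccccc1)(c1ccccc1)C(C)(C)C | intermediate
17 | C9 aldehyde (not isolated) | O=C[C@@]1(C)[C@H](COCc2ccccc2)[C@@](O)(C(C)(C)C(=O)CP(=O)(OC)OC)[C@@H]1CO[Si](c1ccccc1)(c1ccccc1)C(C)(C)C | intermediate
18 | bicyclic enone: seven-membered ring with C7 ketone and C8=C9, C5 hydroxyl | O=C1C=C[C@@]2(C)[C@H](COCc3ccccc3)[C@@](O)(C1(C)C)[C@@H]2CO[Si](c1ccccc1)(c1ccccc1)C(C)(C)C | intermediate
19 | C9 pinacolboronate (not isolated) | O=C1C[C@@H](B3OC(C)(C)C(C)(C)O3)[C@@]2(C)[C@H](COCc4ccccc4)[C@@](O)(C1(C)C)[C@@H]2CO[Si](c1ccccc1)(c1ccccc1)C(C)(C)C | intermediate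
20 | β-hydroxy ketone: C9 hydroxyl, C7 ketone | O=C1C[C@@H](O)[C@@]2(C)[C@H](COCc3ccccc3)[C@@](O)(C1(C)C)[C@@H]2CO[Si](c1ccccc1)(c1ccccc1)C(C)(C)C | intermediate
21 | C9 isovalerate, C7 hydroxyl (anti) | O[C@@H]1C[C@@H](OC(=O)CC(C)C)[C@@]2(C)[C@H](COCc3ccccc3)[C@@](O)(C1(C)C)[C@@H]2CO[Si](c1ccccc1)(c1ccccc1)C(C)(C)C | intermediate
22 | C7 senecioate, C9 isovalerate, C5 hydroxyl | CC(C)=CC(=O)O[C@@H]1C[C@@H](OC(=O)CC(C)C)[C@@]2(C)[C@H](COCc3ccccc3)[C@@](O)(C1(C)C)[C@@H]2CO[Si](c1ccccc1)(c1ccccc1)C(C)(C)C | intermediate
23 | C5 methyl oxalate | CC(C)=CC(=O)O[C@@H]1C[C@@H](OC(=O)CC(C)C)[C@@]2(C)[C@H](COCc3ccccc3)[C@@](OC(=O)C(=O)OC)(C1(C)C)[C@@H]2CO[Si](c1ccccc1)(c1ccccc1)C(C)(C)C | intermediate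
24 | C5-deoxygenated diester | CC(C)=CC(=O)O[C@@H]1C[C@@H](OC(=O)CC(C)C)[C@@]2(C)[C@H](COCc3ccccc3)[C@@H](C1(C)C)[C@@H]2CO[Si](c1ccccc1)(c1ccccc1)C(C)(C)C | intermediate
25 | C3 primary alcohol | CC(C)=CC(=O)O[C@@H]1C[C@@H](OC(=O)CC(C)C)[C@@]2(C)[C@H](COCc3ccccc3)[C@@H](C1(C)C)[C@@H]2CO | intermediate
26 | C3 aldehyde | CC(C)=CC(=O)O[C@@H]1C[C@@H](OC(=O)CC(C)C)[C@@]2(C)[C@H](COCc3ccccc3)[C@@H](C1(C)C)[C@@H]2C=O | intermediate
27 | C3 secondary alcohol (1-hydroxyethyl on C4, both epimers) | CC(C)=CC(=O)O[C@@H]1C[C@@H](OC(=O)CC(C)C)[C@@]2(C)[C@H](COCc3ccccc3)[C@@H](C1(C)C)[C@@H]2C(C)O | intermediate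
28 | diol (hydroxymethyl on C11, 1-hydroxyethyl on C4) | CC(C)=CC(=O)O[C@@H]1C[C@@H](OC(=O)CC(C)C)[C@@]2(C)[C@H](CO)[C@@H](C1(C)C)[C@@H]2C(C)O | intermediate
29 | keto aldehyde (formyl on C11, acetyl on C4) | CC(C)=CC(=O)O[C@@H]1C[C@@H](OC(=O)CC(C)C)[C@@]2(C)[C@H](C=O)[C@@H](C1(C)C)[C@@H]2C(C)=O | intermediate
30 | β-ketophosphonate on C11, acetyl on C4 | CC(C)=CC(=O)O[C@@H]1C[C@@H](OC(=O)CC(C)C)[C@@]2(C)[C@H](C(=O)CP(=O)(OC)OC)[C@@H](C1(C)C)[C@@H]2C(C)=O | intermediate
31 | CNP0214473.1 | CC(C)=CC(=O)O[C@@H]1C[C@@H](OC(=O)CC(C)C)[C@@]2(C)[C@@H]3C(=O)C=C(C)[C@H]2[C@@H]3C1(C)C | target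

Total step count: 22. Longest linear sequence: 21 steps (steps 2 to 22).

Steps most likely to fail

Step 5. Capture of keteniminium ion 10 by the hindered alkene, which two allylic silyloxy groups deactivate inductively, may be slower than decay of the ion, and face selection by the auxiliary may be incomplete.

Step 11. The copper boryl species may add only slowly at C9, which is flanked by the quaternary C10, and the ligand may fail to override the small intrinsic bias, so that both enone faces are attacked. The fallback sets out from enone 18: amine-salt-catalysed asymmetric Weitz–Scheffer epoxidation (aqueous H2O2, 9-amino-9-deoxy-epi-quinine bis(trifluoroacetate), dioxane) gives the 8,9-epoxy ketone F1 with the oxygen on the side of C11. Sodium phenylselenide, generated from (PhSe)2 and NaBH4 in ethanol with acetic acid, cleaves the C8–O bond reductively, and the route is rejoined at 20.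

Step 14. Acylation of the C5 hydroxyl, buried between the quaternary C6 and two ring methines, may stall or be overtaken by acyl migration from O7. The fallback sets out from 22: the potassium alkoxide (KN(SiMe3)2, THF, −78 °C) is trapped with CS2 and then MeI to give the S-methyl xanthate F2, for which Chugaev elimination is excluded because it would need a bridgehead cyclobutene. Bu3SnH and AIBN in toluene then effect a Barton–McCombie reduction, and the route is rejoined at 24.

Further compounds
F1 | step 11 | 8,9-epoxy ketone from 18, epoxide oxygen on the side of C11 | O=C1[C@H]3O[C@H]3[C@@]2(C)[C@H](COCc4ccccc4)[C@@](O)(C1(C)C)[C@@H]2CO[Si](c1ccccc1)(c1ccccc1)C(C)(C)C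
F2 | step 14 | O-(C5) S-methyl xanthate of 22 | CC(C)=CC(=O)O[C@@H]1C[C@@H](OC(=O)CC(C)C)[C@@]2(C)[C@H](COCc3ccccc3)[C@@](OC(=S)SC)(C1(C)C)[C@@H]2CO[Si](c1ccccc1)(c1ccccc1)C(C)(C)C
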